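The flavone is cut at the O1–C8a aryl ether bond of ring C. Ring A is a syringyl unit (C6-OMe, C7-O, C8-OMe) whose two equivalent C–H positions ortho to the C4 carbonyl end up as C8a (bonded to O1) and C5 (OH). One anodic dehydrogenative C–O closure of an open-chain 2-methoxy-1,3-diaryl-1,3-diketone therefore forges O1–C8a and ring C with the 3-methoxy group already in place; a carbonyl-directed hydroxylation then fills C5. The precursor is the racemic diketone carrying a 3,5-dimethoxy-4-pivaloyloxyphenyl ring A and a 3,4,5-tris(pivaloyloxy)phenyl ring B; uniform pivalate masking keeps ring B electron-poor, resists anode and acid, and falls in one final step.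

Key step: step 6

Remark: the 1,3-diketones are drawn and named as diketo tautomers although they exist largely as enols, and a metal salt of a product that lasts only until the acidic work-up is counted as that product.

Step 1
Reactants: 1 acetosyringone; 2 pivaloyl chloride
Product: 3 4-acetyl-2,6-dimethoxyphenyl pivalate
Conditions: PivCl (1.3 equiv), Et3N, DMAP (cat.), CH2Cl2, 0 °C to rt
Reagents that add atoms: pivaloyl chloride (compound 2), CC(C)(C)C(=O)Cl
Why: DMAP-catalysed O-acylation (esterification) of the only phenol through the acylpyridinium ion should proceed despite the two ortho methoxy groups, and the pivalate is chosen because it should withstand the enolate, Lewis acid, anodic and hot trifluoroacetic acid conditions that follow.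

Step 2
Reactants: 4 gallic acid; 2 pivaloyl chloride
Product: 6 3,4,5-tris(pivaloyloxy)benzoic acid, via mixed pivalic anhydride 5 (not isolated)
Conditions: PivCl (4.5 equiv), pyridine, DMAP (cat.), 0 to 40 °C; then H2O, THF, rt
Reagents that add atoms: pivaloyl chloride (compound 2), CC(C)(C)C(=O)Cl; water, O
Why: exhaustive O-acylation (esterification) of the three phenols also converts the carboxyl group into the mixed anhydride, which water should cleave selectively at its unhindered aroyl carbonyl while the aryl pivalates stay intact.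

Step 3
Reactants: 6 3,4,5-tris(pivaloyloxy)benzoic acid
Product: 7 3,4,5-tris(pivaloyloxy)benzoyl chloride
Conditions: (COCl)2, DMF (cat.), CH2Cl2, 0 °C to rt
Reagents that add atoms: oxalyl chloride, O=C(Cl)C(=O)Cl
Why: acid chloride formation through the Vilsmeier-type chloroiminium catalyst is neutral enough to leave the aryl pivalates untouched, and the volatile by-products allow the crude chloride to be used directly.

Step 4
Reactants: 3 4-acetyl-2,6-dimethoxyphenyl pivalate; 7 3,4,5-tris(pivaloyloxy)benzoyl chloride
Product: 9 1-[3,5-dimethoxy-4-(pivaloyloxy)phenyl]-3-[3,4,5-tris(pivaloyloxy)phenyl]propane-1,3-dione, via lithium enolate 8 (not isolated)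
Conditions: LiN(SiMe3)2 (2.2 equiv), THF, −78 °C; then 7 (1.05 equiv), −78 to 0 °C; 1 M HCl
Reagents that add atoms: none
Why: Claisen-type C-acylation of a pre-formed lithium methyl ketone enolate by an aroyl chloride should be fast at low temperature, the second equivalent of base taking up the acidic C–H of the diketone as it forms, while the hindered pivalates outlast the non-nucleophilic amide.

Step 5
Reactants: 9 1-[3,5-dimethoxy-4-(pivaloyloxy)phenyl]-3-[3,4,5-tris(pivaloyloxy)phenyl]propane-1,3-dione
Product: 10 racemic 1-[3,5-dimethoxy-4-(pivaloyloxy)phenyl]-2-methoxy-3-[3,4,5-tris(pivaloyloxy)phenyl]propane-1,3-dione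
Conditions: (PhIO)n (1.2 equiv), BF3·OEt2, MeOH/CH2Cl2, 0 °C to rt
Reagents that add atoms: methanol, CO
Why: hypervalent iodine α-alkoxylation of a β-dicarbonyl compound, in which the enol attacks the BF3-activated trivalent iodine reagent at C2 and methanol then displaces iodobenzene from the C2 iodonium species; the new C2 stereocenter forms without control as the racemate, which is immaterial because step 6 turns it into an sp2 carbon.

Step 6
Reactants: 10 racemic 1-[3,5-dimethoxy-4-(pivaloyloxy)phenyl]-2-methoxy-3-[3,4,5-tris(pivaloyloxy)phenyl]propane-1,3-dione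
Product: 11 3,6,8-trimethoxy-7-(pivaloyloxy)-2-[3,4,5-tris(pivaloyloxy)phenyl]-4H-chromen-4-one
Conditions: graphite anode, Pt cathode, undivided cell, constant current (5 mA cm−2, 2.2 F mol−1), Bu4NPF6 (0.1 M), HFIP, rt
Reagents that add atoms: none
Why: Proposed new method: in 1,1,1,3,3,3-hexafluoropropan-2-ol the anode should remove one electron from ring A, the only arene of 10 that carries two methoxy donors, and the oxygen on the ring B side of the diketone (enol or carbonyl form) then adds to C2 of that ring, which is flanked by one methoxy group and stands para to the other and so bears much of the positive charge; a second electron and two protons are then lost to give the aromatic 4-pyranone while hydrogen forms at the cathode. The closest known reaction types are the anodic dehydrogenative lactonisation of biaryl-2-carboxylic acids to benzocoumarins and the oxidative aryl C–O cyclisations mediated by trivalent iodine reagents, which likewise close a six-membered ring through oxygen onto an arene C–H. Ring C closes as a six-membered ring by attack of oxygen on the ortho carbon (6-endo with respect to the arene, new bond O1–C8a); closure through the central carbon would give a four-membered ring, and ipso attack would give a spiro five-membered cation that cannot rearomatise and should revert. No stereocenter is created, and the racemic C2 center of 10 disappears as it becomes the sp2 carbon C3. The step needs ring A to be oxidised and attacked in preference to ring B, which the three electron-withdrawing pivaloyloxy groups on ring B secure, whereas no choice arises between the two ortho C–H positions of ring A because its local symmetry makes them equivalent. Passing only slightly more than 2 F mol−1, together with the deactivating pyranone carbonyl next to the last ring A C–H (C5), should hold back further oxidation of 11.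

Step 7
Reactants: 11 3,6,8-trimethoxy-7-(pivaloyloxy)-2-[3,4,5-tris(pivaloyloxy)phenyl]-4H-chromen-4-one
Product: 13 5-hydroxy-3,6,8-trimethoxy-7-(pivaloyloxy)-2-[3,4,5-tris(pivaloyloxy)phenyl]-4H-chromen-4-one, via C5 trifluoroacetate 12 (not isolated)
Conditions: [RuCl2(p-cymene)]2 (5 mol %), PhI(OCOCF3)2 (2 equiv), TFA/TFAA, 80 °C; then aq. Na2S2O3, aq. NaHCO3, rt
Reagents that add atoms: [bis(trifluoroacetoxy)iodo]benzene, O=C(O[I](OC(=O)C(F)(F)F)c1ccccc1)C(F)(F)F
Why: ketone-directed C–H oxygenation by divalent ruthenium, a reaction established for the peri C5–H of chromones and flavones, in which the C4 carbonyl steers cycloruthenation to C5 (the only C–H left on ring A), the trivalent iodine oxidant and C–O reductive elimination deliver the C5 trifluoroacetate, and this ester, which shields the new para-methoxyphenol from the oxidant until the excess is quenched, is cleaved by water on work-up while the pivalates survive the anhydrous acid.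

Step 8
Reactants: 13 5-hydroxy-3,6,8-trimethoxy-7-(pivaloyloxy)-2-[3,4,5-tris(pivaloyloxy)phenyl]-4H-chromen-4-one
Product: 14 5,7,3',4',5'-pentahydroxy-3,6,8-trimethoxyflavone (target)
Conditions: NaOMe (8 equiv), degassed MeOH/THF, Ar, 0 °C to rt; then 1 M HCl
Reagents that add atoms: none
Why: base-mediated transesterification (Zemplén-type methanolysis) should release the four aryl pivalates as methyl pivalate and leave the aryl methyl ethers and the C3 enol ether untouched; oxygen is excluded until acidification because the polyphenolates autoxidise, and any base-induced opening and reclosure of ring C would be degenerate since C6 and C8 carry the same group.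

Compound list
1 | acetosyringone (4'-hydroxy-3',5'-dimethoxyacetophenone) | CC(=O)c1cc(OC)c(O)c(OC)c1 | starting material
2 | pivaloyl chloride | CC(C)(C)C(=O)Cl | starting material
3 | 4-acetyl-2,6-dimethoxyphenyl pivalate | CC(=O)c1cc(OC)c(OC(=O)C(C)(C)C)c(OC)c1 | intermediate
4 | gallic acid (3,4,5-trihydroxybenzoic acid) | OC(=O)c1cc(O)c(O)c(O)c1 | starting material
5 | 3,4,5-tris(pivaloyloxy)benzoic pivalic anhydride (not isolated) | CC(C)(C)C(=O)OC(=O)c1cc(OC(=O)C(C)(C)C)c(OC(=O)C(C)(C)C)c(OC(=O)C(C)(C)C)c1 | intermediate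
6 | 3,4,5-tris(pivaloyloxy)benzoic acid | OC(=O)c1cc(OC(=O)C(C)(C)C)c(OC(=O)C(C)(C)C)c(OC(=O)C(C)(C)C)c1 | intermediate
7 | 3,4,5-tris(pivaloyloxy)benzoyl chloride | ClC(=O)c1cc(OC(=O)C(C)(C)C)c(OC(=O)C(C)(C)C)c(OC(=O)C(C)(C)C)c1 | intermediate
8 | lithium 1-[3,5-dimethoxy-4-(pivaloyloxy)phenyl]ethen-1-olate (not isolated) | [Li+].[O-]C(=C)c1cc(OC)c(OC(=O)C(C)(C)C)c(OC)c1 | intermediate
9 | 1-[3,5-dimethoxy-4-(pivaloyloxy)phenyl]-3-[3,4,5-tris(pivaloyloxy)phenyl]propane-1,3-dione (no stereocenter) | COc1cc(C(=O)CC(=O)c2cc(OC(=O)C(C)(C)C)c(OC(=O)C(C)(C)C)c(OC(=O)C(C)(C)C)c2)cc(OC)c1OC(=O)C(C)(C)C | intermediate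
10 | racemic 1-[3,5-dimethoxy-4-(pivaloyloxy)phenyl]-2-methoxy-3-[3,4,5-tris(pivaloyloxy)phenyl]propane-1,3-dione | COc1cc(C(=O)C(OC)C(=O)c2cc(OC(=O)C(C)(C)C)c(OC(=O)C(C)(C)C)c(OC(=O)C(C)(C)C)c2)cc(OC)c1OC(=O)C(C)(C)C | intermediate
11 | 3,6,8-trimethoxy-7-(pivaloyloxy)-2-[3,4,5-tris(pivaloyloxy)phenyl]-4H-chromen-4-one | COc1cc2c(=O)c(OC)c(-c3cc(OC(=O)C(C)(C)C)c(OC(=O)C(C)(C)C)c(OC(=O)C(C)(C)C)c3)oc2c(OC)c1OC(=O)C(C)(C)C | intermediate
12 | 3,6,8-trimethoxy-7-(pivaloyloxy)-5-(trifluoroacetoxy)-2-[3,4,5-tris(pivaloyloxy)phenyl]-4H-chromen-4-one (not isolated) | COc1c(OC(=O)C(F)(F)F)c2c(=O)c(OC)c(-c3cc(OC(=O)C(C)(C)C)c(OC(=O)C(C)(C)C)c(OC(=O)C(C)(C)C)c3)oc2c(OC)c1OC(=O)C(C)(C)C | intermediate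
13 | 5-hydroxy-3,6,8-trimethoxy-7-(pivaloyloxy)-2-[3,4,5-tris(pivaloyloxy)phenyl]-4H-chromen-4-one | COc1c(O)c2c(=O)c(OC)c(-c3cc(OC(=O)C(C)(C)C)c(OC(=O)C(C)(C)C)c(OC(=O)C(C)(C)C)c3)oc2c(OC)c1OC(=O)C(C)(C)C | intermediate
14 | 5,7,3',4',5'-pentahydroxy-3,6,8-trimethoxyflavone (no stereocenter) | COc1c(O)c(OC)c2oc(-c3cc(O)c(O)c(O)c3)c(OC)c(=O)c2c1O | target

Total step count: 8. Longest linear sequence: 7 steps (gallic acid to the target through steps 2 to 8).

Steps most likely to fail

Step 6 (proposed new method). The current may be consumed by electron transfer from the enol or from the cyclised product instead of a clean two-electron closure on ring A, or the ring A radical cation may be too short-lived to be trapped by the weakly nucleophilic oxygen. The fallback uses known chemistry and places a halogen where the C–H stood. It sets out from 3: nuclear bromination with NBS in MeCN should give 4-acetyl-3-bromo-2,6-dimethoxyphenyl pivalate F1, the position ortho to one methoxy group and para to the other being the only activated one. Deprotonation with LiN(SiMe3)2 in THF at −78 °C gives lithium 1-[2-bromo-3,5-dimethoxy-4-(pivaloyloxy)phenyl]ethen-1-olate F2, which is C-acylated with 7 as in step 4 to 1-[2-bromo-3,5-dimethoxy-4-(pivaloyloxy)phenyl]-3-[3,4,5-tris(pivaloyloxy)phenyl]propane-1,3-dione F3. α-Methoxylation as in step 5 gives racemic 1-[2-bromo-3,5-dimethoxy-4-(pivaloyloxy)phenyl]-2-methoxy-3-[3,4,5-tris(pivaloyloxy)phenyl]propane-1,3-dione F4. An Ullmann-type intramolecular O-arylation of the diketone enolate (CuI, 1,10-phenanthroline, K3PO4, toluene, 90 °C), a known way from 1-(2-haloaryl)-1,3-diketones to chromones, then closes ring C and comes back to the route at 11.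

Step 7. The trivalent iodine oxidant may degrade the electron-rich ring A (the new C5 oxygen stands para to the C8 methoxy group, an arrangement prone to quinone formation), or cycloruthenation next to the C6 methoxy group may be sluggish. The fallback replaces C–H oxygenation by halogenation, borylation and oxidation. It sets out from 11: electrophilic bromination with NBS (MeCN, cat. TFA) at C5, the only C–H of ring A and activated by the C6 and C8 methoxy groups, should give 5-bromo-3,6,8-trimethoxy-7-(pivaloyloxy)-2-[3,4,5-tris(pivaloyloxy)phenyl]-4H-chromen-4-one F5. Miyaura borylation (B2pin2, KOAc, Pd(OAc)2, SPhos, dioxane, 90 °C; zerovalent palladium forms in the flask) gives 3,6,8-trimethoxy-7-(pivaloyloxy)-5-(4,4,5,5-tetramethyl-1,3,2-dioxaborolan-2-yl)-2-[3,4,5-tris(pivaloyloxy)phenyl]-4H-chromen-4-one F6. Buffered oxidation of the boronate (30% aq. H2O2, NaHCO3, THF, 0 °C to rt) comes back to the route at 13.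

Step 5. The α-oxidation may stop short or run on to a second oxidation at C2, and the acidic methanol may cause retro-Claisen cleavage of the diketone or partial methanolysis of aryl pivalates. The fallback replaces the iodane displacement by a carbenoid O–H insertion. It sets out from 9: Regitz diazo transfer (4-acetamidobenzenesulfonyl azide, Et3N, MeCN, rt) should give 2-diazo-1-[3,5-dimethoxy-4-(pivaloyloxy)phenyl]-3-[3,4,5-tris(pivaloyloxy)phenyl]propane-1,3-dione F7. Rh2(OAc)4-catalysed O–H insertion of the derived carbenoid into methanol (MeOH/CH2Cl2, rt) then comes back to the route at 10.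

Further compounds
F1 | step 6 | 4-acetyl-3-bromo-2,6-dimethoxyphenyl pivalate | CC(=O)c1cc(OC)c(OC(=O)C(C)(C)C)c(OC)c1Br
F2 | step 6 | lithium 1-[2-bromo-3,5-dimethoxy-4-(pivaloyloxy)phenyl]ethen-1-olate | [Li+].[O-]C(=C)c1cc(OC)c(OC(=O)C(C)(C)C)c(OC)c1Br
F3 | step 6 | 1-[2-bromo-3,5-dimethoxy-4-(pivaloyloxy)phenyl]-3-[3,4,5-tris(pivaloyloxy)phenyl]propane-1,3-dione | COc1cc(C(=O)CC(=O)c2cc(OC(=O)C(C)(C)C)c(OC(=O)C(C)(C)C)c(OC(=O)C(C)(C)C)c2)c(Br)c(OC)c1OC(=O)C(C)(C)C
F4 | step 6 | racemic 1-[2-bromo-3,5-dimethoxy-4-(pivaloyloxy)phenyl]-2-methoxy-3-[3,4,5-tris(pivaloyloxy)phenyl]propane-1,3-dione | COc1cc(C(=O)C(OC)C(=O)c2cc(OC(=O)C(C)(C)C)c(OC(=O)C(C)(C)C)c(OC(=O)C(C)(C)C)c2)c(Br)c(OC)c1OC(=O)C(C)(C)C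
F5 | step 7 | 5-bromo-3,6,8-trimethoxy-7-(pivaloyloxy)-2-[3,4,5-tris(pivaloyloxy)phenyl]-4H-chromen-4-one | COc1c(Br)c2c(=O)c(OC)c(-c3cc(OC(=O)C(C)(C)C)c(OC(=O)C(C)(C)C)c(OC(=O)C(C)(C)C)c3)oc2c(OC)c1OC(=O)C(C)(C)C
F6 | step 7 | 3,6,8-trimethoxy-7-(pivaloyloxy)-5-(4,4,5,5-tetramethyl-1,3,2-dioxaborolan-2-yl)-2-[3,4,5-tris(pivaloyloxy)phenyl]-4H-chromen-4-one | COc1c(B4OC(C)(C)C(C)(C)O4)c2c(=O)c(OC)c(-c3cc(OC(=O)C(C)(C)C)c(OC(=O)C(C)(C)C)c(OC(=O)C(C)(C)C)c3)oc2c(OC)c1OC(=O)C(C)(C)C
F7 | step 5 | 2-diazo-1-[3,5-dimethoxy-4-(pivaloyloxy)phenyl]-3-[3,4,5-tris(pivaloyloxy)phenyl]propane-1,3-dione | COc1cc(C(=O)C(=[N+]=[N-])C(=O)c2cc(OC(=O)C(C)(C)C)c(OC(=O)C(C)(C)C)c(OC(=O)C(C)(C)C)c2)cc(OC)c1OC(=O)C(C)(C)C
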